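## Retrosynthetic overview

- The target comes from a regioselective, cis-selective hydride reduction of the corresponding epoxyquinone, which sets the carbinol centre.
- The epoxyquinone comes from an enantioselective nucleophilic epoxidation of 2-farnesyl-5-methoxy-1,4-benzoquinone. The oxirane is the only ring that is built; the six-membered ring is carried through from catechol.
- The quinone comes from the key C–C bond (side-chain C1' to ring carbon): carbonyl allylation of 4,5-dimethoxy-1,2-benzoquinone with farnesylbarium chloride, then acid-induced hydrolysis and dehydration to the para-quinone.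
- The two fragments come from catechol (oxidative methoxylation) and (2E,6E)-farnesol (chloride).

"Farnesyl" below means (2E,6E)-3,7,11-trimethyldodeca-2,6,10-trien-1-yl.

Of two pseudoenantiomeric cinchona-derived phase-transfer catalysts, the one that gives the (1R,6S) epoxide is used in step 4.

## Route

Step 1
Reactants: 1 catechol (benzene-1,2-diol)
Product: 2 4,5-dimethoxy-1,2-benzoquinone (4,5-dimethoxycyclohexa-3,5-diene-1,2-dione)
Conditions: NaIO3, MeOH, rt, 48 h
Reagents that add atoms: methanol, SMILES CO (two equivalents)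
Why: Oxidation of catechol to the o-quinone followed by two rounds of conjugate (Michael) addition of methanol and re-oxidation, which stops at 2 because both positions beta to the carbonyls are then vinylogous esters; no stereocentre is formed.

Step 2
Reactants: 3 (2E,6E)-farnesol
Product: 5 (2E,6E)-farnesyl chloride, via farnesyl mesylate 4 (not isolated)
Conditions: MsCl, 2,4,6-collidine, LiCl, DMF, 0 °C
Reagents that add atoms: lithium chloride, SMILES [Li+].[Cl-]
Why: Collington–Meyers chlorination, in which in situ mesylation is followed by SN2 displacement by chloride at the primary allylic carbon, so there is no allylic transposition and both E double bonds are kept.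

Step 3
Reactants: 5 (2E,6E)-farnesyl chloride; 2 4,5-dimethoxy-1,2-benzoquinone
Product: 8 2-methoxy-5-farnesyl-1,4-benzoquinone, via farnesylbarium chloride 6 (not isolated), via quinol adduct 7 (not isolated)
Conditions: BaI2, lithium biphenylide (2 equiv), THF, rt; 5, −78 °C; then 2, THF, −78 °C; 1 M HCl, THF–H2O, 0 °C to rt
Reagents that add atoms: water, SMILES O (oxygen of the new C4 carbonyl)
Why: Yamamoto-type allylbarium carbonyl allylation, in which the reagent adds through its unsubstituted alpha carbon with retention of the 2E geometry to one of the two equivalent carbonyls of the symmetric quinone, and on acidification the hydroxy enol ether 7 hydrolyses and dehydrates (Stork–Danheiser-type transposition) to the para-quinone, so the transient carbinol centre is lost and no stereocentre is set.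

Step 4
Reactants: 8 2-methoxy-5-farnesyl-1,4-benzoquinone
Product: 9 (1R,6S)-4-methoxy-1-farnesyl-7-oxabicyclo[4.1.0]hept-3-ene-2,5-dione
Conditions: 30% aq H2O2, LiOH, 10 mol % N-(9-anthracenylmethyl)cinchoninium or N-(9-anthracenylmethyl)cinchonidinium bromide (whichever leads to the 1R,6S epoxide), toluene, −10 °C
Reagents that add atoms: hydrogen peroxide, SMILES OO
Why: Weitz–Scheffer nucleophilic epoxidation under chiral phase-transfer catalysis (by analogy with 2-alkyl-1,4-naphthoquinones), in which hydroperoxide adds only to the alkyl-substituted ring double bond (the methoxy-bearing one is a vinylogous ester and the farnesyl olefins are not electrophilic) and the chiral ion pair selects the face, setting C1 (R) and C6 (S) together as a cis-fused oxirane.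

Step 5
Reactants: 9 (1R,6S)-4-methoxy-1-farnesyl-7-oxabicyclo[4.1.0]hept-3-ene-2,5-dione
Product: 10 (1R,5S,6R)-5-hydroxy-4-methoxy-1-farnesyl-7-oxabicyclo[4.1.0]hept-3-en-2-one (yanuthone X2)
Conditions: NaBH4, CeCl3·7H2O, MeOH, −78 °C
Reagents that add atoms: none
Why: Luche 1,2-reduction, in which hydride attacks the more electrophilic and less hindered C5 ketone (the C2 carbonyl is a vinylogous ester next to the quaternary carbon) from the face opposite the oxirane oxygen, giving the cis epoxy alcohol with C5 (S); the C6 descriptor changes from S to R only through CIP priorities.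

## Compound list

1 | catechol (benzene-1,2-diol) | Oc1ccccc1O | starting material
2 | 4,5-dimethoxy-1,2-benzoquinone | COC1=CC(=O)C(=O)C=C1OC | intermediate
3 | (2E,6E)-farnesol, (2E,6E)-3,7,11-trimethyldodeca-2,6,10-trien-1-ol | OC/C=C(\C)CC/C=C(\C)CCC=C(C)C | starting material
4 | (2E,6E)-farnesyl methanesulfonate (not isolated) | CS(=O)(=O)OC/C=C(\C)CC/C=C(\C)CCC=C(C)C | intermediate
5 | (2E,6E)-farnesyl chloride | ClC/C=C(\C)CC/C=C(\C)CCC=C(C)C | intermediate
6 | (2E,6E)-farnesylbarium chloride (not isolated) | Cl[Ba]C/C=C(\C)CC/C=C(\C)CCC=C(C)C | intermediate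
7 | 6-hydroxy-3,4-dimethoxy-6-farnesylcyclohexa-2,4-dien-1-one, racemic at C6 (not isolated) | COC1=CC(=O)C(O)(C/C=C(\C)CC/C=C(\C)CCC=C(C)C)C=C1OC | intermediate
8 | 2-methoxy-5-farnesylcyclohexa-2,5-diene-1,4-dione | COC1=CC(=O)C(C/C=C(\C)CC/C=C(\C)CCC=C(C)C)=CC1=O | intermediate
9 | (1R,6S)-4-methoxy-1-farnesyl-7-oxabicyclo[4.1.0]hept-3-ene-2,5-dione | COC1=CC(=O)[C@]2(C/C=C(\C)CC/C=C(\C)CCC=C(C)C)O[C@@H]2C1=O | intermediate
10 | (1R,5S,6R)-5-hydroxy-4-methoxy-1-farnesyl-7-oxabicyclo[4.1.0]hept-3-en-2-one (yanuthone X2) | COC1=CC(=O)[C@]2(C/C=C(\C)CC/C=C(\C)CCC=C(C)C)O[C@@H]2[C@@H]1O | target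

## Step count and risks

Total step count: 5. Longest linear sequence: 4 steps (catechol through steps 1, 3, 4, 5; equally farnesol through steps 2, 3, 4, 5).

**Step 3 (most likely to fail).** The barium reagent may transfer an electron to quinone 2, or attack through its gamma carbon, instead of adding cleanly to the carbonyl. I know of no direct precedent for this addition to 2; it rests on analogy with allylbarium additions to ketones and organometallic additions to other alkoxy-substituted quinones and squarates. Fallback: make the same bond by SN2 alkylation of an aryl organometallic. Setting out from 5, commercial 1-bromo-2,4,5-trimethoxybenzene is treated with n-BuLi (THF, −78 °C), then CuBr·SMe2, then 5, to give 1,2,4-trimethoxy-5-farnesylbenzene F1. Oxidative demethylation of F1 with (NH4)2Ce(NO3)6 in MeCN–H2O at 0 °C gives the para-quinone and so comes back to the route at 8.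

**Step 4.** The enantiomeric excess may be low with either pseudoenantiomeric catalyst, since the precedent is for naphthoquinones, not this benzoquinone. Fallback: give up catalyst control and resolve at the end. Setting out from 8, epoxidation with 30% H2O2 and Na2CO3 in THF–H2O at 0 °C without a chiral salt gives 9 as a racemate with its enantiomer, (1S,6R)-4-methoxy-1-farnesyl-7-oxabicyclo[4.1.0]hept-3-ene-2,5-dione F2. The conditions of step 5 then give 10 together with its enantiomer, (1S,5R,6S)-5-hydroxy-4-methoxy-1-farnesyl-7-oxabicyclo[4.1.0]hept-3-en-2-one F3. Kinetic resolution with Burkholderia cepacia lipase and vinyl acetate in tert-butyl methyl ether at 30 °C is expected (Kazlauskas rule, the methoxy-vinyl side taken as the large group) to acetylate F3 to (1S,5R,6S)-4-methoxy-2-oxo-1-farnesyl-7-oxabicyclo[4.1.0]hept-3-en-5-yl acetate F4. The unreacted alcohol is separated by chromatography, which comes back to the route at 10.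

**Step 5.** Hydride may be delivered mainly from the oxirane face, giving the trans alcohol. Fallback: accept that product and invert it. Setting out from 9, the trans epoxy alcohol (1R,5R,6R)-5-hydroxy-4-methoxy-1-farnesyl-7-oxabicyclo[4.1.0]hept-3-en-2-one F5 is subjected to Mitsunobu inversion (4-nitrobenzoic acid, PPh3, DIAD, THF, 0 °C) to give (1R,5S,6R)-4-methoxy-2-oxo-1-farnesyl-7-oxabicyclo[4.1.0]hept-3-en-5-yl 4-nitrobenzoate F6. Methanolysis with K2CO3 in MeOH at 0 °C comes back to the route at 10.

## Further compounds

F1 | step 3 | 1,2,4-trimethoxy-5-farnesylbenzene | COc1cc(OC)c(C/C=C(\C)CC/C=C(\C)CCC=C(C)C)cc1OC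
F2 | step 4 | (1S,6R)-4-methoxy-1-farnesyl-7-oxabicyclo[4.1.0]hept-3-ene-2,5-dione | COC1=CC(=O)[C@@]2(C/C=C(\C)CC/C=C(\C)CCC=C(C)C)O[C@H]2C1=O
F3 | step 4 | (1S,5R,6S)-5-hydroxy-4-methoxy-1-farnesyl-7-oxabicyclo[4.1.0]hept-3-en-2-one | COC1=CC(=O)[C@@]2(C/C=C(\C)CC/C=C(\C)CCC=C(C)C)O[C@H]2[C@H]1O
F4 | step 4 | (1S,5R,6S)-4-methoxy-2-oxo-1-farnesyl-7-oxabicyclo[4.1.0]hept-3-en-5-yl acetate | COC1=CC(=O)[C@@]2(C/C=C(\C)CC/C=C(\C)CCC=C(C)C)O[C@H]2[C@H]1OC(C)=O
F5 | step 5 | (1R,5R,6R)-5-hydroxy-4-methoxy-1-farnesyl-7-oxabicyclo[4.1.0]hept-3-en-2-one | COC1=CC(=O)[C@]2(C/C=C(\C)CC/C=C(\C)CCC=C(C)C)O[C@@H]2[C@H]1O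
F6 | step 5 | (1R,5S,6R)-4-methoxy-2-oxo-1-farnesyl-7-oxabicyclo[4.1.0]hept-3-en-5-yl 4-nitrobenzoate | COC1=CC(=O)[C@]2(C/C=C(\C)CC/C=C(\C)CCC=C(C)C)O[C@@H]2[C@@H]1OC(=O)c1ccc(cc1)N(=O)=O
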